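The route rests on the bond between C3, the tertiary carbinol carbon of the five-membered ring, and ring-fusion C3a, which lies α to the C4 oxygen of the seven-membered ring. A rhodium carbenoid at C3a of a preformed cycloheptenone inserts into the C3–H bond of a side-chain silyl ether. This single operation closes the cyclopentane, turns a secondary carbinol into the hindered tertiary one with retention and fixes the cis ring fusion. The precursor is a 2-diazocyclohept-6-enone carrying a quaternary methyl-bearing C8a, a silyl-protected C8 carbinol and a (3S)-silyloxy-4-methylpentyl chain; its C5=C6 enone blocks C5 and is later relayed into the C6=C7 position.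

Key step: step 15

Remark: azulene locants are used for the bicycle (C3 carbinol, C3a and C8a ring fusion, C4 and C8 oxygenated, C6 methyl-bearing), β means the face of the C8a methyl group, and starting materials 1, 6, 7, 24 and the named reagents are taken to be catalogue compounds.

Step 1
Reactants: 1 methyl 4-methyl-3-oxopentanoate
Product: 2 methyl (3S)-3-hydroxy-4-methylpentanoate
Conditions: H2 (50 atm), RuCl2[(R)-BINAP] (0.2 mol%), MeOH, 50 °C
Reagents that add atoms: none
Why: Noyori asymmetric hydrogenation of a β-keto ester; the (R)-BINAP–ruthenium catalyst should deliver hydrogen to the ketone face that gives the (3S) carbinol, which becomes C3 of the target.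

Step 2
Reactants: 2 methyl (3S)-3-hydroxy-4-methylpentanoate
Product: 3 methyl (3S)-4-methyl-3-(triethylsilyloxy)pentanoate
Conditions: Et3SiCl, imidazole, CH2Cl2, 0 °C to rt
Reagents that add atoms: chlorotriethylsilane, CC[Si](CC)(CC)Cl
Why: Standard silylation of a secondary alcohol; the triethylsilyl ether later activates the C3–H bond for insertion, shields it less than a bulkier silyl group and stays removable once it has become tertiary.

Step 3
Reactants: 3 methyl (3S)-4-methyl-3-(triethylsilyloxy)pentanoate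
Product: 4 (3S)-4-methyl-3-(triethylsilyloxy)pentan-1-ol
Conditions: iBu2AlH (2.5 equiv), CH2Cl2, −78 to 0 °C; Rochelle salt work-up
Reagents that add atoms: none
Why: Hydride reduction of the ester to the primary alcohol, which leaves the silyl ether and the stereocentre untouched.

Step 4
Reactants: 4 (3S)-4-methyl-3-(triethylsilyloxy)pentan-1-ol
Product: 5 (3S)-1-bromo-4-methyl-3-(triethylsilyloxy)pentane
Conditions: CBr4, PPh3, imidazole, CH2Cl2, 0 °C
Reagents that add atoms: carbon tetrabromide, BrC(Br)(Br)Br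
Why: Appel bromination of the primary alcohol, buffered so that the silyl ether survives, gives the precursor of the side-chain Grignard reagent.

Step 5
Reactants: 6 ethyl glyoxylate; 7 2-methylpropene
Product: 8 ethyl (2R)-2-hydroxy-4-methylpent-4-enoate
Conditions: (R)-BINOL (10 mol%), TiCl2(OiPr)2 (10 mol%), 4 Å molecular sieves, CH2Cl2, −30 °C
Reagents that add atoms: none
Why: Catalytic asymmetric glyoxylate–ene reaction; the titanium binaphtholate should shield one aldehyde face so that isobutene adds to give the (2R) carbinol, which carries C8, C7, C6 and the C6 methyl group and later directs the quaternary centre.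

Step 6
Reactants: 8 ethyl (2R)-2-hydroxy-4-methylpent-4-enoate
Product: 9 (2R)-2-hydroxy-N-methoxy-N,4-dimethylpent-4-enamide
Conditions: MeNH(OMe)·HCl (2.5 equiv), iPrMgCl (5 equiv), THF, −20 to 0 °C
Reagents that add atoms: N,O-dimethylhydroxylamine hydrochloride, CNOC.Cl
Why: Direct conversion of the ester into the Weinreb amide by the magnesium amide; the neighbouring magnesium alkoxide formed first keeps the stereocentre from enolising.

Step 7
Reactants: 5 (3S)-1-bromo-4-methyl-3-(triethylsilyloxy)pentane; 9 (2R)-2-hydroxy-N-methoxy-N,4-dimethylpent-4-enamide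
Product: 11 (4R,8S)-4-hydroxy-2,9-dimethyl-8-(triethylsilyloxy)dec-1-en-5-one, via Grignard reagent 10 (not isolated)
Conditions: 5, Mg, THF, 45 °C; separately 9, iPrMgCl (1.0 equiv), THF, −20 °C; then 10 (1.4 equiv), −20 to 0 °C; aq. NH4Cl
Reagents that add atoms: none
Why: Weinreb ketone synthesis; the Grignard reagent should add once to the chelated amide of the preformed magnesium alkoxide, joining C1 to the future C8a without touching either stereocentre.

Step 8
Reactants: 11 (4R,8S)-4-hydroxy-2,9-dimethyl-8-(triethylsilyloxy)dec-1-en-5-one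
Product: 13 (5R)-5-(2-methylprop-2-en-1-yl)-4-[(3S)-4-methyl-3-(triethylsilyloxy)pentyl]furan-2(5H)-one, via ylide ester 12 (not isolated)
Conditions: Ph3P=C=C=O (1.2 equiv), toluene, 90 °C
Reagents that add atoms: (triphenylphosphoranylidene)ketene, O=C=C=P(c1ccccc1)(c1ccccc1)c1ccccc1
Why: The hydroxyl group adds to the ketene to give an acyl ylide that closes by intramolecular Wittig olefination of the ketone, which builds the butenolide (C3a and C4 are introduced) and leaves C8 unchanged.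

Step 9
Reactants: 13 (5R)-5-(2-methylprop-2-en-1-yl)-4-[(3S)-4-methyl-3-(triethylsilyloxy)pentyl]furan-2(5H)-one
Product: 15 (4R,5R)-4-methyl-5-(2-methylprop-2-en-1-yl)-4-[(3S)-4-methyl-3-(triethylsilyloxy)pentyl]oxolan-2-one, via silyl ketene acetal 14 (not isolated)
Conditions: Me2CuLi (3 equiv, from CuI and MeLi), Me3SiCl (5 equiv), THF–Et2O, −78 to −20 °C; aq. NH4Cl
Reagents that add atoms: lithium dimethylcuprate, [Li+].C[Cu-]C
Why: Lithium dialkylcuprate conjugate addition accelerated by the silyl chloride; methyl should add to the β-carbon of the butenolide on the face anti to the C8 2-methylallyl group, which sets the quaternary C8a as (R) by 1,2-induction.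

Step 10
Reactants: 15 (4R,5R)-4-methyl-5-(2-methylprop-2-en-1-yl)-4-[(3S)-4-methyl-3-(triethylsilyloxy)pentyl]oxolan-2-one
Product: 16 (3R,4R)-4-hydroxy-N-methoxy-N,3,6-trimethyl-3-[(3S)-4-methyl-3-(triethylsilyloxy)pentyl]hept-6-enamide
Conditions: MeNH(OMe)·HCl (3 equiv), iPrMgCl (6 equiv), THF, −15 to 0 °C; crude product used at once
Reagents that add atoms: N,O-dimethylhydroxylamine hydrochloride, CNOC.Cl
Why: Ring-opening aminolysis of the γ-lactone by the magnesium amide gives the Weinreb amide at C4 and frees the C8 hydroxyl without affecting the stereocentres.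

Step 11
Reactants: 16 (3R,4R)-4-hydroxy-N-methoxy-N,3,6-trimethyl-3-[(3S)-4-methyl-3-(triethylsilyloxy)pentyl]hept-6-enamide
Product: 17 (3R,4R)-N-methoxy-N,3,6-trimethyl-3-[(3S)-4-methyl-3-(triethylsilyloxy)pentyl]-4-(triethylsilyloxy)hept-6-enamide
Conditions: Et3SiOTf, 2,6-lutidine, CH2Cl2, −78 to 0 °C
Reagents that add atoms: triethylsilyl trifluoromethanesulfonate, CC[Si](CC)(CC)OS(=O)(=O)C(F)(F)F
Why: Silylation of the hindered neopentyl-type carbinol with the silyl triflate blocks relactonisation and gives a C8 protecting group that has no C–H bond within 1,5 reach of the later carbenoid.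

Step 12
Reactants: 17 (3R,4R)-N-methoxy-N,3,6-trimethyl-3-[(3S)-4-methyl-3-(triethylsilyloxy)pentyl]-4-(triethylsilyloxy)hept-6-enamide
Product: 18 (5R,6R)-5,8-dimethyl-5-[(3S)-4-methyl-3-(triethylsilyloxy)pentyl]-6-(triethylsilyloxy)nona-1,8-dien-3-one
Conditions: CH2=CHMgBr (2.5 equiv), THF, −78 to 0 °C; inverse quench into cold aq. citric acid
Reagents that add atoms: vinylmagnesium bromide, C=C[Mg]Br
Why: Weinreb ketone synthesis; the stable chelated adduct prevents double addition and the acidic inverse quench removes the liberated amine before it can add to the vinyl ketone.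

Step 13
Reactants: 18 (5R,6R)-5,8-dimethyl-5-[(3S)-4-methyl-3-(triethylsilyloxy)pentyl]-6-(triethylsilyloxy)nona-1,8-dien-3-one
Product: 19 (5R,6R)-3,6-dimethyl-6-[(3S)-4-methyl-3-(triethylsilyloxy)pentyl]-5-(triethylsilyloxy)cyclohept-2-en-1-one
Conditions: second-generation Grubbs catalyst RuCl2(=CHPh)(PCy3)(H2IMes) (5 mol%), CH2Cl2 (3 mM), 40 °C
Reagents that add atoms: none
Why: Ring-closing metathesis between the vinyl ketone and the 1,1-disubstituted alkene; the quaternary C8a favours closure of the seven-membered ring and the trisubstituted C5=C6 enone results.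

Step 14
Reactants: 19 (5R,6R)-3,6-dimethyl-6-[(3S)-4-methyl-3-(triethylsilyloxy)pentyl]-5-(triethylsilyloxy)cyclohept-2-en-1-one
Product: 21 (3R,4R)-2-diazo-3,6-dimethyl-3-[(3S)-4-methyl-3-(triethylsilyloxy)pentyl]-4-(triethylsilyloxy)cyclohept-6-en-1-one, via trifluoroacetyl ketone 20 (not isolated)
Conditions: LiN(SiMe3)2 (1.1 equiv), THF, −78 °C; CF3CO2CH2CF3 (1.2 equiv); cold dilute HCl work-up; then MeSO2N3 (1.5 equiv), Et3N (1.5 equiv), H2O (1 equiv), MeCN, rt
Reagents that add atoms: methanesulfonyl azide, CS(=O)(=O)N=[N+]=[N-]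
Why: Deacylative (Regitz-type) diazo transfer; kinetic deprotonation of the enone can only occur at the α′ carbon C3a because C5 is an alkene carbon, the enolate is trifluoroacetylated, and the sulfonyl azide then delivers N2 to C3a with loss of the trifluoroacetyl group.

Step 15
Reactants: 21 (3R,4R)-2-diazo-3,6-dimethyl-3-[(3S)-4-methyl-3-(triethylsilyloxy)pentyl]-4-(triethylsilyloxy)cyclohept-6-en-1-one
Product: 22 (3S,3aR,8R,8aR)-6,8a-dimethyl-3-(propan-2-yl)-3,8-bis(triethylsilyloxy)-2,3,3a,7,8,8a-hexahydroazulen-4(1H)-one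
Conditions: Rh2(OAc)4 (1 mol%), CH2Cl2 (10 mM), slow addition of 21, rt
Reagents that add atoms: none
Why: Rh2(OAc)4 expels N2 from 21 to give an electrophilic rhodium carbenoid at C3a, whose empty p orbital accepts the C3–H σ bond in a three-centre transition state that forms C3–C3a and C3a–H together as the metal leaves. The closest known reaction type is the dirhodium-catalysed intramolecular 1,5 C–H insertion of α-diazo ketones next to an ether or silyl ether oxygen. The five-membered ring (C3a, C8a, C1, C2, C3) closes in the 1,5 mode through a chair-like six-membered array that includes the migrating hydrogen. C3 is set with retention, so the (S) carbinol of 5 becomes the (3S) tertiary silyl ether; C3a is set by C8a, because only a pseudo-axial C1 chain can bring C3–H onto the carbenoid p lobe and it does so on its own face, which leaves the C3a hydrogen cis to the C8a methyl group. The step needs site selectivity for C3–H, which the substrate secures: this bond is a methine activated by the silyloxy group and the only one in a 1,5 relation, C8a is quaternary so no 1,2-hydride shift can compete, the ring alkene is tied up in the enone and cannot be cyclopropanated, and the C8 silyl ether has no C–H bond closer than the 1,6 position.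

Step 16
Reactants: 22 (3S,3aR,8R,8aR)-6,8a-dimethyl-3-(propan-2-yl)-3,8-bis(triethylsilyloxy)-2,3,3a,7,8,8a-hexahydroazulen-4(1H)-one
Product: 23 (3S,3aS,4R,8R,8aR)-6,8a-dimethyl-3-(propan-2-yl)-3,8-bis(triethylsilyloxy)-1,2,3,3a,4,7,8,8a-octahydroazulen-4-ol
Conditions: NaBH4, CeCl3·7H2O, MeOH, −40 °C
Reagents that add atoms: none
Why: Luche 1,2-reduction of the enone; hydride should attack C4 from the β face, next to the C3a hydrogen and away from the C3a–C3 bond and the α-isopropyl group on the concave side of the cis-fused bicycle, which gives the 4α alcohol (4R).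

Step 17
Reactants: 24 4-hydroxybenzoic acid
Product: 26 4-(tert-butyldimethylsilyloxy)benzoyl chloride, via silyl ester 25 (not isolated)
Conditions: tBuMe2SiCl (2.3 equiv), imidazole, DMF, rt; aqueous work-up; then (COCl)2 (1.2 equiv), DMF (cat.), CH2Cl2, 0 °C to rt
Reagents that add atoms: tert-butylchlorodimethylsilane, CC(C)(C)[Si](C)(C)Cl; oxalyl chloride, O=C(Cl)C(Cl)=O
Why: Silylation of both acidic groups followed by conversion of the silyl ester into the acid chloride by the chloroiminium reagent under neutral conditions, which leaves the aryl silyl ether in place.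

Step 18
Reactants: 23 (3S,3aS,4R,8R,8aR)-6,8a-dimethyl-3-(propan-2-yl)-3,8-bis(triethylsilyloxy)-1,2,3,3a,4,7,8,8a-octahydroazulen-4-ol; 26 4-(tert-butyldimethylsilyloxy)benzoyl chloride
Product: 27 (3S,3aS,4R,8R,8aR)-6,8a-dimethyl-3-(propan-2-yl)-3,8-bis(triethylsilyloxy)-1,2,3,3a,4,7,8,8a-octahydroazulen-4-yl 4-(tert-butyldimethylsilyloxy)benzoate
Conditions: 26 (1.5 equiv), Et3N, DMAP (0.5 equiv), CH2Cl2, 0 to 40 °C
Reagents that add atoms: none
Why: DMAP-catalysed acylation of the only free hydroxyl group installs the protected 4-hydroxybenzoate at C4 with retention.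

Step 19
Reactants: 27 (3S,3aS,4R,8R,8aR)-6,8a-dimethyl-3-(propan-2-yl)-3,8-bis(triethylsilyloxy)-1,2,3,3a,4,7,8,8a-octahydroazulen-4-yl 4-(tert-butyldimethylsilyloxy)benzoate
Product: 28 (3S,3aS,4R,8R,8aR)-8-hydroxy-6,8a-dimethyl-3-(propan-2-yl)-3-(triethylsilyloxy)-1,2,3,3a,4,7,8,8a-octahydroazulen-4-yl 4-(tert-butyldimethylsilyloxy)benzoate
Conditions: PPTS (0.2 equiv), MeOH–CH2Cl2 (1:1), 0 °C to rt
Reagents that add atoms: none
Why: Acid-catalysed methanolysis of a triethylsilyl ether; the secondary C8 ether should be cleaved while the tertiary C3 ether, buried between the isopropyl group and the ring fusion, and the acid-stable aryl silyl ether remain.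

Step 20
Reactants: 28 (3S,3aS,4R,8R,8aR)-8-hydroxy-6,8a-dimethyl-3-(propan-2-yl)-3-(triethylsilyloxy)-1,2,3,3a,4,7,8,8a-octahydroazulen-4-yl 4-(tert-butyldimethylsilyloxy)benzoate
Product: 30 (3S,3aS,4R,8aR)-6,8a-dimethyl-8-oxo-3-(propan-2-yl)-3-(triethylsilyloxy)-1,2,3,3a,4,5,8,8a-octahydroazulen-4-yl 4-(tert-butyldimethylsilyloxy)benzoate, via deconjugated enone 29 (not isolated)
Conditions: Dess–Martin periodinane (1.5 equiv), NaHCO3, CH2Cl2, 0 °C to rt; aq. Na2S2O3–NaHCO3 work-up; then p-TsOH·H2O (5 mol%), CH2Cl2, rt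
Reagents that add atoms: none
Why: Dess–Martin oxidation of the C8 alcohol followed by acid-catalysed isomerisation of the β,γ-unsaturated ketone through its dienol, which moves the alkene from C5=C6 into conjugation with the C8 carbonyl (C6=C7) and erases the C8 stereocentre after it has set C8a; acid is chosen over base because a dienolate could expel the C4 aroyloxy group.

Step 21
Reactants: 30 (3S,3aS,4R,8aR)-6,8a-dimethyl-8-oxo-3-(propan-2-yl)-3-(triethylsilyloxy)-1,2,3,3a,4,5,8,8a-octahydroazulen-4-yl 4-(tert-butyldimethylsilyloxy)benzoate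
Product: 31 (3S,3aS,4R,8R,8aR)-8-hydroxy-6,8a-dimethyl-3-(propan-2-yl)-3-(triethylsilyloxy)-1,2,3,3a,4,5,8,8a-octahydroazulen-4-yl 4-(tert-butyldimethylsilyloxy)benzoate
Conditions: (S)-2-methyl-CBS-oxazaborolidine (0.5 equiv), catecholborane (1.8 equiv), toluene, −78 °C; MeOH quench
Reagents that add atoms: none
Why: Corey–Bakshi–Shibata reduction; the oxazaborolidine should bind the ketone oxygen on the side of the flat C7 alkenyl flank, away from the quaternary C8a, and deliver hydride in the 1,2 sense to the α face, giving the 8β alcohol (8R) under catalyst control.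

Step 22
Reactants: 31 (3S,3aS,4R,8R,8aR)-8-hydroxy-6,8a-dimethyl-3-(propan-2-yl)-3-(triethylsilyloxy)-1,2,3,3a,4,5,8,8a-octahydroazulen-4-yl 4-(tert-butyldimethylsilyloxy)benzoate
Product: 32 (3S,3aS,4R,8R,8aR)-6,8a-dimethyl-8-(3-methylbutanoyloxy)-3-(propan-2-yl)-3-(triethylsilyloxy)-1,2,3,3a,4,5,8,8a-octahydroazulen-4-yl 4-(tert-butyldimethylsilyloxy)benzoate
Conditions: Me2CHCH2COCl (2 equiv), pyridine, DMAP (0.1 equiv), CH2Cl2, 0 °C to rt
Reagents that add atoms: 3-methylbutanoyl chloride, CC(C)CC(Cl)=O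
Why: Acylation of the secondary allylic alcohol with the acid chloride; no other free hydroxyl group is present.

Step 23
Reactants: 32 (3S,3aS,4R,8R,8aR)-6,8a-dimethyl-8-(3-methylbutanoyloxy)-3-(propan-2-yl)-3-(triethylsilyloxy)-1,2,3,3a,4,5,8,8a-octahydroazulen-4-yl 4-(tert-butyldimethylsilyloxy)benzoate
Product: 33 (3S,3aS,4R,8R,8aR)-3-hydroxy-6,8a-dimethyl-8-(3-methylbutanoyloxy)-3-(propan-2-yl)-1,2,3,3a,4,5,8,8a-octahydroazulen-4-yl 4-hydroxybenzoate
Conditions: HF·pyridine, pyridine, THF, 0 °C to rt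
Reagents that add atoms: none
Why: Fluoride-mediated desilylation under buffered conditions removes the aryl silyl ether and the tertiary triethylsilyl ether and spares both esters and the allylic system, giving the target.

Compound list

1 | methyl 4-methyl-3-oxopentanoate | COC(=O)CC(=O)C(C)C | starting material
2 | methyl (3S)-3-hydroxy-4-methylpentanoate | COC(=O)C[C@H](O)C(C)C | intermediate
3 | methyl (3S)-4-methyl-3-(triethylsilyloxy)pentanoate | COC(=O)C[C@H](O[Si](CC)(CC)CC)C(C)C | intermediate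
4 | (3S)-4-methyl-3-(triethylsilyloxy)pentan-1-ol | OCC[C@H](O[Si](CC)(CC)CC)C(C)C | intermediate
5 | (3S)-1-bromo-4-methyl-3-(triethylsilyloxy)pentane | BrCC[C@H](O[Si](CC)(CC)CC)C(C)C | intermediate
6 | ethyl glyoxylate | CCOC(=O)C=O | starting material
7 | 2-methylpropene | CC(C)=C | starting material
8 | ethyl (2R)-2-hydroxy-4-methylpent-4-enoate | CCOC(=O)[C@H](O)CC(C)=C | intermediate
9 | (2R)-2-hydroxy-N-methoxy-N,4-dimethylpent-4-enamide | CON(C)C(=O)[C@H](O)CC(C)=C | intermediate
10 | [(3S)-4-methyl-3-(triethylsilyloxy)pentyl]magnesium bromide | Br[Mg]CC[C@H](O[Si](CC)(CC)CC)C(C)C | intermediate (not isolated)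
11 | (4R,8S)-4-hydroxy-2,9-dimethyl-8-(triethylsilyloxy)dec-1-en-5-one | CC(C)[C@@H](O[Si](CC)(CC)CC)CCC(=O)[C@H](O)CC(C)=C | intermediate
12 | (4R,8S)-2,9-dimethyl-5-oxo-8-(triethylsilyloxy)dec-1-en-4-yl (triphenyl-λ5-phosphanylidene)acetate | CC(C)[C@@H](O[Si](CC)(CC)CC)CCC(=O)[C@@H](CC(C)=C)OC(=O)C=P(c1ccccc1)(c1ccccc1)c1ccccc1 | intermediate (not isolated)
13 | (5R)-5-(2-methylprop-2-en-1-yl)-4-[(3S)-4-methyl-3-(triethylsilyloxy)pentyl]furan-2(5H)-one | O=C1C=C(CC[C@H](O[Si](CC)(CC)CC)C(C)C)[C@@H](CC(C)=C)O1 | intermediate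
14 | (2R,3R)-3-methyl-2-(2-methylprop-2-en-1-yl)-3-[(3S)-4-methyl-3-(triethylsilyloxy)pentyl]-5-(trimethylsilyloxy)-2,3-dihydrofuran | C[Si](C)(C)OC1=C[C@@](C)(CC[C@H](O[Si](CC)(CC)CC)C(C)C)[C@@H](CC(C)=C)O1 | intermediate (not isolated)
15 | (4R,5R)-4-methyl-5-(2-methylprop-2-en-1-yl)-4-[(3S)-4-methyl-3-(triethylsilyloxy)pentyl]oxolan-2-one | O=C1C[C@@](C)(CC[C@H](O[Si](CC)(CC)CC)C(C)C)[C@@H](CC(C)=C)O1 | intermediate
16 | (3R,4R)-4-hydroxy-N-methoxy-N,3,6-trimethyl-3-[(3S)-4-methyl-3-(triethylsilyloxy)pentyl]hept-6-enamide | CON(C)C(=O)C[C@@](C)(CC[C@H](O[Si](CC)(CC)CC)C(C)C)[C@H](O)CC(C)=C | intermediate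
17 | (3R,4R)-N-methoxy-N,3,6-trimethyl-3-[(3S)-4-methyl-3-(triethylsilyloxy)pentyl]-4-(triethylsilyloxy)hept-6-enamide | CON(C)C(=O)C[C@@](C)(CC[C@H](O[Si](CC)(CC)CC)C(C)C)[C@H](O[Si](CC)(CC)CC)CC(C)=C | intermediate
18 | (5R,6R)-5,8-dimethyl-5-[(3S)-4-methyl-3-(triethylsilyloxy)pentyl]-6-(triethylsilyloxy)nona-1,8-dien-3-one | C=CC(=O)C[C@@](C)(CC[C@H](O[Si](CC)(CC)CC)C(C)C)[C@H](O[Si](CC)(CC)CC)CC(C)=C | intermediate
19 | (5R,6R)-3,6-dimethyl-6-[(3S)-4-methyl-3-(triethylsilyloxy)pentyl]-5-(triethylsilyloxy)cyclohept-2-en-1-one | CC1=CC(=O)C[C@@](C)(CC[C@H](O[Si](CC)(CC)CC)C(C)C)[C@H](O[Si](CC)(CC)CC)C1 | intermediate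
20 | (5R,6R)-3,6-dimethyl-6-[(3S)-4-methyl-3-(triethylsilyloxy)pentyl]-5-(triethylsilyloxy)-7-(trifluoroacetyl)cyclohept-2-en-1-one (C7 epimers and enol form) | CC1=CC(=O)C(C(=O)C(F)(F)F)[C@@](C)(CC[C@H](O[Si](CC)(CC)CC)C(C)C)[C@H](O[Si](CC)(CC)CC)C1 | intermediate (not isolated)
21 | (3R,4R)-2-diazo-3,6-dimethyl-3-[(3S)-4-methyl-3-(triethylsilyloxy)pentyl]-4-(triethylsilyloxy)cyclohept-6-en-1-one | CC1=CC(=O)C(=[N+]=[N-])[C@@](C)(CC[C@H](O[Si](CC)(CC)CC)C(C)C)[C@H](O[Si](CC)(CC)CC)C1 | intermediate (key-step precursor)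
22 | (3S,3aR,8R,8aR)-6,8a-dimethyl-3-(propan-2-yl)-3,8-bis(triethylsilyloxy)-2,3,3a,7,8,8a-hexahydroazulen-4(1H)-one | CC1=CC(=O)[C@@H]2[C@@](C)(CC[C@]2(O[Si](CC)(CC)CC)C(C)C)[C@H](O[Si](CC)(CC)CC)C1 | intermediate (key-step product)
23 | (3S,3aS,4R,8R,8aR)-6,8a-dimethyl-3-(propan-2-yl)-3,8-bis(triethylsilyloxy)-1,2,3,3a,4,7,8,8a-octahydroazulen-4-ol | CC1=C[C@@H](O)[C@@H]2[C@@](C)(CC[C@]2(O[Si](CC)(CC)CC)C(C)C)[C@H](O[Si](CC)(CC)CC)C1 | intermediate
24 | 4-hydroxybenzoic acid | OC(=O)c1ccc(O)cc1 | starting material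
25 | tert-butyldimethylsilyl 4-(tert-butyldimethylsilyloxy)benzoate | CC(C)(C)[Si](C)(C)OC(=O)c1ccc(O[Si](C)(C)C(C)(C)C)cc1 | intermediate (not isolated)
26 | 4-(tert-butyldimethylsilyloxy)benzoyl chloride | CC(C)(C)[Si](C)(C)Oc1ccc(cc1)C(Cl)=O | intermediate
27 | (3S,3aS,4R,8R,8aR)-6,8a-dimethyl-3-(propan-2-yl)-3,8-bis(triethylsilyloxy)-1,2,3,3a,4,7,8,8a-octahydroazulen-4-yl 4-(tert-butyldimethylsilyloxy)benzoate | CC1=C[C@@H](OC(=O)c3ccc(O[Si](C)(C)C(C)(C)C)cc3)[C@@H]2[C@@](C)(CC[C@]2(O[Si](CC)(CC)CC)C(C)C)[C@H](O[Si](CC)(CC)CC)C1 | intermediate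
28 | (3S,3aS,4R,8R,8aR)-8-hydroxy-6,8a-dimethyl-3-(propan-2-yl)-3-(triethylsilyloxy)-1,2,3,3a,4,7,8,8a-octahydroazulen-4-yl 4-(tert-butyldimethylsilyloxy)benzoate | CC1=C[C@@H](OC(=O)c3ccc(O[Si](C)(C)C(C)(C)C)cc3)[C@@H]2[C@@](C)(CC[C@]2(O[Si](CC)(CC)CC)C(C)C)[C@H](O)C1 | intermediate
29 | (3S,3aS,4R,8aR)-6,8a-dimethyl-8-oxo-3-(propan-2-yl)-3-(triethylsilyloxy)-1,2,3,3a,4,7,8,8a-octahydroazulen-4-yl 4-(tert-butyldimethylsilyloxy)benzoate | CC1=C[C@@H](OC(=O)c3ccc(O[Si](C)(C)C(C)(C)C)cc3)[C@@H]2[C@@](C)(CC[C@]2(O[Si](CC)(CC)CC)C(C)C)C(=O)C1 | intermediate (not isolated)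
30 | (3S,3aS,4R,8aR)-6,8a-dimethyl-8-oxo-3-(propan-2-yl)-3-(triethylsilyloxy)-1,2,3,3a,4,5,8,8a-octahydroazulen-4-yl 4-(tert-butyldimethylsilyloxy)benzoate | CC1=CC(=O)[C@]2(C)CC[C@](O[Si](CC)(CC)CC)(C(C)C)[C@@H]2[C@H](OC(=O)c3ccc(O[Si](C)(C)C(C)(C)C)cc3)C1 | intermediate
31 | (3S,3aS,4R,8R,8aR)-8-hydroxy-6,8a-dimethyl-3-(propan-2-yl)-3-(triethylsilyloxy)-1,2,3,3a,4,5,8,8a-octahydroazulen-4-yl 4-(tert-butyldimethylsilyloxy)benzoate | CC1=C[C@@H](O)[C@]2(C)CC[C@](O[Si](CC)(CC)CC)(C(C)C)[C@@H]2[C@H](OC(=O)c3ccc(O[Si](C)(C)C(C)(C)C)cc3)C1 | intermediate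
32 | (3S,3aS,4R,8R,8aR)-6,8a-dimethyl-8-(3-methylbutanoyloxy)-3-(propan-2-yl)-3-(triethylsilyloxy)-1,2,3,3a,4,5,8,8a-octahydroazulen-4-yl 4-(tert-butyldimethylsilyloxy)benzoate | CC1=C[C@@H](OC(=O)CC(C)C)[C@]2(C)CC[C@](O[Si](CC)(CC)CC)(C(C)C)[C@@H]2[C@H](OC(=O)c3ccc(O[Si](C)(C)C(C)(C)C)cc3)C1 | intermediate
33 | (3S,3aS,4R,8R,8aR)-3-hydroxy-6,8a-dimethyl-8-(3-methylbutanoyloxy)-3-(propan-2-yl)-1,2,3,3a,4,5,8,8a-octahydroazulen-4-yl 4-hydroxybenzoate | CC1=C[C@@H](OC(=O)CC(C)C)[C@]2(C)CC[C@](O)(C(C)C)[C@@H]2[C@H](OC(=O)c2ccc(O)cc2)C1 | target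

Total step count: 23. Longest linear sequence: 20 steps (1 to 33 through steps 1–4, 7–16 and 18–23).

Steps most likely to fail

Step 15. Process at risk: the carbenoid, crowded by the quaternary C8a, may be used up by dimerisation, by 1,6-insertion at the isopropyl methine or by attack of the C3 ether oxygen before it reaches the C3–H bond. Fallback: close the five-membered ring on the lactone and the seven-membered ring last. The fallback sets out from lactone 15. Trifluoroacetylation of its lithium enolate would give the trifluoroacetyl lactone F1, used crude, and methanesulfonyl azide with Et3N the diazo lactone F2. With Rh2(OAc)4 the ester carbenoid of F2 sits in a flat five-membered ring and can reach only the C3–H bond in the 1,5 mode. Since two five-membered rings can only be cis-fused, it should give the bicyclic lactone F3 with retention at C3. The magnesium amide of step 10 would open F3 to the hydroxy Weinreb amide F4, Et3SiOTf would give the bis(silyl ether) F5, and vinylmagnesium bromide the vinyl ketone F6. Ring-closing metathesis as in step 13 would then close the seven-membered ring, and the fallback comes back to the route at 22.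

Step 20. Process at risk: under the isomerisation conditions the dienol of 29, or the product 30 itself, may lose the C4 aroyloxy group by vinylogous β-elimination, or the allylic ester of 29 may ionise. Fallback: move the alkene by saturation and regiospecific dehydrogenation instead of by isomerisation. The fallback sets out from 28. Hydroxyl-directed hydrogenation with [Ir(cod)(PCy3)(py)]PF6 and H2 in CH2Cl2, which should not cleave the allylic ester, would give the saturated alcohol F7. Dess–Martin oxidation would give the saturated ketone F8, which can enolise only toward C7, and Me3SiOTf with Et3N the silyl enol ether F9. Pd(OAc)2 in MeCN (Saegusa–Ito oxidation) would then give the enone under neutral conditions, and the fallback comes back at 30.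

Step 21. Process at risk: poor facial selectivity at C8 if the inherent bias of the cis-fused bicycle opposes the catalyst. Fallback: aim for the other face and invert during esterification. The fallback sets out from 30. The enantiomeric (R)-2-methyl-CBS-oxazaborolidine with catecholborane would give the 8α alcohol F10. Mitsunobu esterification of F10 with 3-methylbutanoic acid (PPh3, diisopropyl azodicarboxylate, toluene) would install the isovalerate with inversion, and the fallback comes back at 32, bypassing steps 21 and 22.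

Further compounds

F1 | step 15 | (4R,5R)-4-methyl-5-(2-methylprop-2-en-1-yl)-4-[(3S)-4-methyl-3-(triethylsilyloxy)pentyl]-3-(trifluoroacetyl)oxolan-2-one | O=C1C(C(=O)C(F)(F)F)[C@@](C)(CC[C@H](O[Si](CC)(CC)CC)C(C)C)[C@@H](CC(C)=C)O1
F2 | step 15 | (4R,5R)-3-diazo-4-methyl-5-(2-methylprop-2-en-1-yl)-4-[(3S)-4-methyl-3-(triethylsilyloxy)pentyl]oxolan-2-one | O=C1C(=[N+]=[N-])[C@@](C)(CC[C@H](O[Si](CC)(CC)CC)C(C)C)[C@@H](CC(C)=C)O1
F3 | step 15 | cis-fused 3a-methyl-3-(2-methylprop-2-en-1-yl)-6-(propan-2-yl)-6-(triethylsilyloxy)hexahydro-1H-cyclopenta[c]furan-1-one, configured as in 22 | O=C1[C@@H]2[C@@](C)(CC[C@]2(O[Si](CC)(CC)CC)C(C)C)[C@@H](CC(C)=C)O1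
F4 | step 15 | 2-[(1R)-1-hydroxy-3-methylbut-3-en-1-yl]-N-methoxy-N,2-dimethyl-5-(propan-2-yl)-5-(triethylsilyloxy)cyclopentane-1-carboxamide, ring configured as in 22 | CON(C)C(=O)[C@@H]1[C@@](C)(CC[C@]1(O[Si](CC)(CC)CC)C(C)C)[C@H](O)CC(C)=C
F5 | step 15 | N-methoxy-N,2-dimethyl-2-[(1R)-3-methyl-1-(triethylsilyloxy)but-3-en-1-yl]-5-(propan-2-yl)-5-(triethylsilyloxy)cyclopentane-1-carboxamide, ring configured as in 22 | CON(C)C(=O)[C@@H]1[C@@](C)(CC[C@]1(O[Si](CC)(CC)CC)C(C)C)[C@H](O[Si](CC)(CC)CC)CC(C)=C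
F6 | step 15 | 1-{2-methyl-2-[(1R)-3-methyl-1-(triethylsilyloxy)but-3-en-1-yl]-5-(propan-2-yl)-5-(triethylsilyloxy)cyclopentyl}prop-2-en-1-one, ring configured as in 22 | C=CC(=O)[C@@H]1[C@@](C)(CC[C@]1(O[Si](CC)(CC)CC)C(C)C)[C@H](O[Si](CC)(CC)CC)CC(C)=C
F7 | step 20 | 8β-hydroxy-6α,8a-dimethyl-3-(propan-2-yl)-3-(triethylsilyloxy)decahydroazulen-4-yl 4-(tert-butyldimethylsilyloxy)benzoate, other centres as in 28 | C[C@H]1C[C@@H](OC(=O)c3ccc(O[Si](C)(C)C(C)(C)C)cc3)[C@@H]2[C@@](C)(CC[C@]2(O[Si](CC)(CC)CC)C(C)C)[C@H](O)C1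
F8 | step 20 | 6α,8a-dimethyl-8-oxo-3-(propan-2-yl)-3-(triethylsilyloxy)decahydroazulen-4-yl 4-(tert-butyldimethylsilyloxy)benzoate, other centres as in 28 | C[C@H]1C[C@@H](OC(=O)c3ccc(O[Si](C)(C)C(C)(C)C)cc3)[C@@H]2[C@@](C)(CC[C@]2(O[Si](CC)(CC)CC)C(C)C)C(=O)C1
F9 | step 20 | 6α,8a-dimethyl-3-(propan-2-yl)-3-(triethylsilyloxy)-8-(trimethylsilyloxy)-1,2,3,3a,4,5,6,8a-octahydroazulen-4-yl 4-(tert-butyldimethylsilyloxy)benzoate, other centres as in 28 | C[C@H]1C[C@@H](OC(=O)c3ccc(O[Si](C)(C)C(C)(C)C)cc3)[C@@H]2[C@@](C)(CC[C@]2(O[Si](CC)(CC)CC)C(C)C)C(O[Si](C)(C)C)=C1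
F10 | step 21 | (3S,3aS,4R,8S,8aR)-8-hydroxy-6,8a-dimethyl-3-(propan-2-yl)-3-(triethylsilyloxy)-1,2,3,3a,4,5,8,8a-octahydroazulen-4-yl 4-(tert-butyldimethylsilyloxy)benzoate | CC1=C[C@H](O)[C@]2(C)CC[C@](O[Si](CC)(CC)CC)(C(C)C)[C@@H]2[C@H](OC(=O)c3ccc(O[Si](C)(C)C(C)(C)C)cc3)C1
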